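Ring numbering: C1 = quaternary oxirane carbon carrying C7H2OBz, C2 = CHOH, C3 = CHOBz, C4=C5 = alkene, C6 = oxirane CH. The strategy rests on the C1–O–C6 oxirane lying next to the C4=C5 alkene and anti to the cis C2/C3 oxygens: a 1,3-diene monoepoxide, which is what a C1,C4-epidioxide gives when it loses one oxygen.
Disconnection A (oxirane, last ring): the C6–O bond, back to a 2,3-dioxabicyclo[2.2.2]oct-5-ene bridged across C1/C4. Forward, PPh3 takes the oxygen on C4 and the C1 oxygen closes on C6 while the alkene moves from C5=C6 to C4=C5.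
Disconnection B (peroxide bridge): C1–O and C4–O, back to the 1-(benzoyloxymethyl)cyclohexa-1,3-diene acetonide plus singlet oxygen, added anti to the acetonide.
Disconnection C: C1–C7 by Stille hydroxymethylation of the acetonide of (1S,2S)-3-bromocyclohexa-3,5-diene-1,2-diol, which supplies the carbocycle and the C2/C3 stereocentres.
Ring order: carbocycle bought, then dioxolane (temporary), peroxide bridge, oxirane. The acetonide is exchanged for C3–OBz/C2–OSiEt3 while the acid-tolerant peroxide is still in place, because a vinyl oxirane would not survive acetonide hydrolysis; buffered fluoride ends the route.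

Key step: step 8

Remark: descriptors of the ring compounds from 7 on use the ring numbering above; the descriptor changes at C3 (9 to 10) and at C1 (12 to 13) are CIP priority changes only, no centre is inverted.

Step 1
Reactants: 1 (1S,2S)-3-bromocyclohexa-3,5-diene-1,2-diol
Product: 2 (3aS,7aS)-4-bromo-2,2-dimethyl-3a,7a-dihydro-1,3-benzodioxole
Conditions: 2,2-dimethoxypropane, TsOH·H2O (cat.), acetone, 0 °C to rt
Reagents that add atoms: 2,2-dimethoxypropane, COC(C)(C)OC
Why: Acid-catalysed transacetalisation (acetonide formation) is fast for the cis-diol, touches neither stereocentre, stops dehydration of the diene diol to the phenol and gives the cis-fused dioxolane that will shield one diene face in step 4.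

Step 2
Reactants: 2 (3aS,7aS)-4-bromo-2,2-dimethyl-3a,7a-dihydro-1,3-benzodioxole; 3 (tributylstannyl)methanol
Product: 4 [(3aR,7aS)-2,2-dimethyl-3a,7a-dihydro-1,3-benzodioxol-4-yl]methanol
Conditions: Pd(PPh3)4 (5 mol %), 1,4-dioxane (degassed), 80 °C
Reagents that add atoms: (tributylstannyl)methanol, CCCC[Sn](CCCC)(CCCC)CO
Why: Stille coupling, in which zerovalent palladium inserts into the vinyl C–Br bond and the α-oxygenated CH2OH group is transferred from tin in preference to butyl, so C7 is attached to C1 with the acetal stereocentres as spectators.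

Step 3
Reactants: 4 [(3aR,7aS)-2,2-dimethyl-3a,7a-dihydro-1,3-benzodioxol-4-yl]methanol; 5 benzoyl chloride
Product: 6 [(3aR,7aS)-2,2-dimethyl-3a,7a-dihydro-1,3-benzodioxol-4-yl]methyl benzoate
Conditions: BzCl, pyridine, DMAP (cat.), CH2Cl2, 0 °C
Reagents that add atoms: benzoyl chloride, O=C(Cl)c1ccccc1
Why: Base-mediated acylation (esterification) of the unhindered primary allylic alcohol installs the C7 benzoate that the target keeps.

Step 4
Reactants: 6 [(3aR,7aS)-2,2-dimethyl-3a,7a-dihydro-1,3-benzodioxol-4-yl]methyl benzoate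
Product: 7 [(1R,2S,3R,4R)-1,4-epidioxy-2,3-(isopropylidenedioxy)cyclohex-5-en-1-yl]methyl benzoate
Conditions: O2, tetraphenylporphyrin (cat.), CH2Cl2, hν (visible), −30 °C
Reagents that add atoms: dioxygen (singlet oxygen generated in the flask), O=O
Why: Singlet-oxygen [4+2] cycloaddition across the s-cis-locked diene termini C1 and C4 should outrun any ene pathway, and O2 approaches the face anti to the cis-fused acetonide, whose endo methyl covers the syn face, which sets C1 (and the transient C4 centre) with the C1–O bond anti to the C2/C3 oxygens.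

Step 5
Reactants: 7 [(1R,2S,3R,4R)-1,4-epidioxy-2,3-(isopropylidenedioxy)cyclohex-5-en-1-yl]methyl benzoate
Product: 8 [(1R,2S,3R,4R)-1,4-epidioxy-2,3-dihydroxycyclohex-5-en-1-yl]methyl benzoate
Conditions: TFA/H2O (9:1), 0 °C
Reagents that add atoms: none
Why: Acid-catalysed acetal hydrolysis frees the cis-diol while the dialkyl peroxide (its allylic C–O bonds inductively deactivated, and no base present to start a Kornblum–DeLaMare fragmentation) and the benzoate should tolerate cold aqueous acid; no stereocentre is involved.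

Step 6
Reactants: 8 [(1R,2S,3R,4R)-1,4-epidioxy-2,3-dihydroxycyclohex-5-en-1-yl]methyl benzoate; 5 benzoyl chloride
Product: 9 [(1R,2S,3R,4R)-3-(benzoyloxy)-1,4-epidioxy-2-hydroxycyclohex-5-en-1-yl]methyl benzoate
Conditions: BzCl (1.05 equiv), pyridine, CH2Cl2, −30 to 0 °C
Reagents that add atoms: benzoyl chloride, O=C(Cl)c1ccccc1
Why: Kinetic site-selective acylation, since C3–OH is flanked only by the C4–H bridgehead whereas C2–OH is gauche to C7H2OBz on quaternary C1, so one equivalent of acid chloride at low temperature should give the C3 monoester, pyridine being too weak a base to remove the C4 hydrogen.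

Step 7
Reactants: 9 [(1R,2S,3R,4R)-3-(benzoyloxy)-1,4-epidioxy-2-hydroxycyclohex-5-en-1-yl]methyl benzoate
Product: 10 [(1R,2S,3S,4R)-3-(benzoyloxy)-1,4-epidioxy-2-(triethylsilyloxy)cyclohex-5-en-1-yl]methyl benzoate
Conditions: TESOTf, 2,6-lutidine, CH2Cl2, −78 °C
Reagents that add atoms: triethylsilyl trifluoromethanesulfonate, CC[Si](CC)(CC)OS(=O)(=O)C(F)(F)F
Why: Silyl triflate/lutidine silylation caps the hindered C2–OH within minutes at low temperature, so that no free hydroxyl can exchange into the phosphorus intermediates of step 8 or relay benzoyl migration, and the silyl ether can later be removed without acid.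

Step 8
Reactants: 10 [(1R,2S,3S,4R)-3-(benzoyloxy)-1,4-epidioxy-2-(triethylsilyloxy)cyclohex-5-en-1-yl]methyl benzoate
Product: 12 [(1S,2S,3S,6S)-3-(benzoyloxy)-1,6-epoxy-2-(triethylsilyloxy)cyclohex-4-en-1-yl]methyl benzoate, via alkoxyphosphonium alkoxide 11 (not isolated)
Conditions: PPh3 (1.1 equiv), CH2Cl2 (anhydrous), 0 °C to rt
Reagents that add atoms: none
Why: Triphenylphosphine forms a P–O bond at the peroxide oxygen on secondary C4 (the oxygen on quaternary C1 is screened by C7H2OBz and the C2 silyl ether), so the O–O bond breaks to the C4 alkoxyphosphonium/C1 alkoxide 11. The C1 alkoxide then attacks C6 on its own face while Ph3P=O leaves from C4 on that same face (syn SN2′) and the alkene moves from C5=C6 to C4=C5. The closest known reaction type is the phosphine or phosphite monodeoxygenation of 2,3-dioxabicyclo[2.2.2]oct-5-enes (1,4-epidioxides of cyclohexa-1,3-dienes) to 3,4-epoxycyclohexenes. The oxirane is closed in 3-exo-trig mode by O-alkylation at C6 with allylic transposition. The new stereocentre C6 is controlled by C1: the oxygen is tethered to C1 and can only bond to the adjacent C6 on the face it already occupies, the face chosen by singlet oxygen anti to the C2/C3 oxygens, so the cis-fused oxirane ends up anti to OSiEt3/OBz. The selectivity needed is regiochemical (phosphorus on the C4 oxygen, otherwise the C4–C5 oxirane with a C1=C6 alkene would form); it is secured by the steric difference between the two bridgeheads and the easier departure of the phosphine oxide from secondary allylic C4, while the absence of hydrogen on C1 and of any free hydroxyl shuts down fragmentation and phosphorane exchange.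

Step 9
Reactants: 12 [(1S,2S,3S,6S)-3-(benzoyloxy)-1,6-epoxy-2-(triethylsilyloxy)cyclohex-4-en-1-yl]methyl benzoate
Product: 13 [(1R,2S,3S,6S)-3-(benzoyloxy)-1,6-epoxy-2-hydroxycyclohex-4-en-1-yl]methyl benzoate
Conditions: TBAF, AcOH (1:1), THF, 0 °C to rt
Reagents that add atoms: none
Why: Fluoride-induced Si–O cleavage (desilylation) buffered with acetic acid keeps the medium near neutral, so the acid-labile vinyl oxirane should be untouched and the C2 alkoxide is protonated before the cis C3 benzoate can migrate; no stereocentre is involved.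

Compound list
1 | (1S,2S)-3-bromocyclohexa-3,5-diene-1,2-diol | BrC1=CC=C[C@H](O)[C@@H]1O | starting material
2 | (3aS,7aS)-4-bromo-2,2-dimethyl-3a,7a-dihydro-1,3-benzodioxole | BrC1=CC=C[C@@H]2OC(C)(C)O[C@H]12 | intermediate
3 | (tributylstannyl)methanol | CCCC[Sn](CCCC)(CCCC)CO | starting material
4 | [(3aR,7aS)-2,2-dimethyl-3a,7a-dihydro-1,3-benzodioxol-4-yl]methanol | OCC1=CC=C[C@@H]2OC(C)(C)O[C@H]12 | intermediate
5 | benzoyl chloride | O=C(Cl)c1ccccc1 | starting material
6 | [(3aR,7aS)-2,2-dimethyl-3a,7a-dihydro-1,3-benzodioxol-4-yl]methyl benzoate | O=C(OCC1=CC=C[C@@H]2OC(C)(C)O[C@H]12)c1ccccc1 | intermediate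
7 | [(1R,2S,3R,4R)-1,4-epidioxy-2,3-(isopropylidenedioxy)cyclohex-5-en-1-yl]methyl benzoate (O–O bridge anti to the acetonide) | O=C(OC[C@]12OO[C@H](C=C1)[C@@H]3OC(C)(C)O[C@H]23)c1ccccc1 | intermediate
8 | [(1R,2S,3R,4R)-1,4-epidioxy-2,3-dihydroxycyclohex-5-en-1-yl]methyl benzoate | O=C(OC[C@]12OO[C@H](C=C1)[C@H](O)[C@@H]2O)c1ccccc1 | intermediate
9 | [(1R,2S,3R,4R)-3-(benzoyloxy)-1,4-epidioxy-2-hydroxycyclohex-5-en-1-yl]methyl benzoate | O=C(OC[C@]12OO[C@H](C=C1)[C@H](OC(=O)c3ccccc3)[C@@H]2O)c1ccccc1 | intermediate
10 | [(1R,2S,3S,4R)-3-(benzoyloxy)-1,4-epidioxy-2-(triethylsilyloxy)cyclohex-5-en-1-yl]methyl benzoate | O=C(OC[C@]12OO[C@H](C=C1)[C@H](OC(=O)c3ccccc3)[C@@H]2O[Si](CC)(CC)CC)c1ccccc1 | intermediate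
11 | C4 (triphenylphosphonio)oxy C1 alkoxide betaine of 10 (O–O cleaved, both oxygens still on the face anti to OSiEt3/OBz) | O=C(OC[C@]1([O-])C=C[C@@H](O[P+](c2ccccc2)(c2ccccc2)c2ccccc2)[C@H](OC(=O)c2ccccc2)[C@@H]1O[Si](CC)(CC)CC)c1ccccc1 | intermediate (not isolated)
12 | [(1S,2S,3S,6S)-3-(benzoyloxy)-1,6-epoxy-2-(triethylsilyloxy)cyclohex-4-en-1-yl]methyl benzoate | O=C(OC[C@]12O[C@H]1C=C[C@H](OC(=O)c3ccccc3)[C@@H]2O[Si](CC)(CC)CC)c1ccccc1 | intermediate
13 | [(1R,2S,3S,6S)-3-(benzoyloxy)-1,6-epoxy-2-hydroxycyclohex-4-en-1-yl]methyl benzoate | O=C(OC[C@]12O[C@H]1C=C[C@H](OC(=O)c1ccccc1)[C@@H]2O)c1ccccc1 | target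

Total step count: 9. Longest linear sequence: 9 steps (1 to 13).

Steps most likely to fail

Step 8. What may go wrong: P–O bond formation at the C1 peroxide oxygen (or ionisation of a phosphorane in the reverse sense) would deliver the oxygen to C5 and give the regioisomeric oxirane. Adventitious water could also intercept the betaine and cause net reduction to the ene-1,4-diol. Fallback (peracid epoxidation of a diene in place of peroxide collapse), setting out from 1: silylation (TESCl, imidazole, DMAP, DMF) gives the bis(triethylsilyl) ether of the bromodiene diol F1. Stille coupling with 3 and benzoylation with 5, run as in steps 2 and 3, give the bis-TES dienylmethanol F2 and the bis-TES dienylmethyl benzoate F3. mCPBA/NaHCO3 (CH2Cl2, 0 °C) should epoxidise the trisubstituted, more nucleophilic C1=C6 bond on the face anti to the C2 silyloxy group, giving the bis-TES vinyl epoxide F4. TBAF/AcOH then frees the epoxy diol F5. Catalyst-controlled monobenzoylation of the cis-diol at the less hindered C3–OH (BzCl, i-Pr2NEt, 2-aminoethyl diphenylborinate cat., MeCN, rt) comes back to the route at 13.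

Step 6. What may go wrong: insufficient discrimination between the two secondary hydroxyls (acylation at C2 or double acylation), or base-induced fragmentation of the peroxide at C4–H during the acylation. Fallback (protect both, unmask one), setting out from 8: TESOTf/2,6-lutidine (CH2Cl2, −78 °C) gives the bis-TES endoperoxide F6. The less hindered C3 silyl ether is then cleaved selectively under acidic, peroxide-safe conditions (HF·pyridine, pyridine/THF, −10 °C; over- and under-reacted material can be resilylated and recycled), giving the C2-mono-TES C3-alcohol F7. Benzoylation of its only free hydroxyl (BzCl, pyridine, CH2Cl2, 0 °C) comes back to the route at 10.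

Step 2. What may go wrong: thermal Diels–Alder dimerisation of the cyclohexadiene and sluggish transfer of the hydroxymethyl group from tin (competing butyl transfer or protodestannylation) at the temperature the coupling needs. Fallback (low-temperature organolithium formylation, then reduction), setting out from 2: bromine–lithium exchange (t-BuLi, 2 equiv, Et2O, −78 °C) gives the dienyllithium F8. Trapping with DMF gives the dienal F9. Luche reduction (NaBH4, CeCl3·7H2O, MeOH, −40 °C) comes back to the route at 4.

Further compounds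
F1 | step 8 | (5S,6S)-1-bromo-5,6-bis(triethylsilyloxy)cyclohexa-1,3-diene (bis-TES ether of 1) | BrC1=CC=C[C@H](O[Si](CC)(CC)CC)[C@@H]1O[Si](CC)(CC)CC
F2 | step 8 | [cis-5,6-bis(triethylsilyloxy)cyclohexa-1,3-dien-1-yl]methanol, configuration of 1 retained | OCC1=CC=C[C@H](O[Si](CC)(CC)CC)[C@@H]1O[Si](CC)(CC)CC
F3 | step 8 | [cis-5,6-bis(triethylsilyloxy)cyclohexa-1,3-dien-1-yl]methyl benzoate, configuration of 1 retained | O=C(OCC1=CC=C[C@H](O[Si](CC)(CC)CC)[C@@H]1O[Si](CC)(CC)CC)c1ccccc1
F4 | step 8 | [1,6-epoxy-2,3-bis(triethylsilyloxy)cyclohex-4-en-1-yl]methyl benzoate, oxirane anti to both silyloxy groups | O=C(OC[C@]12O[C@H]1C=C[C@H](O[Si](CC)(CC)CC)[C@@H]2O[Si](CC)(CC)CC)c1ccccc1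
F5 | step 8 | [(1R,2S,3S,6S)-1,6-epoxy-2,3-dihydroxycyclohex-4-en-1-yl]methyl benzoate | O=C(OC[C@]12O[C@H]1C=C[C@H](O)[C@@H]2O)c1ccccc1
F6 | step 6 | [1,4-epidioxy-2,3-bis(triethylsilyloxy)cyclohex-5-en-1-yl]methyl benzoate, configuration of 8 retained | O=C(OC[C@]12OO[C@H](C=C1)[C@H](O[Si](CC)(CC)CC)[C@@H]2O[Si](CC)(CC)CC)c1ccccc1
F7 | step 6 | [1,4-epidioxy-3-hydroxy-2-(triethylsilyloxy)cyclohex-5-en-1-yl]methyl benzoate, configuration of 8 retained | O=C(OC[C@]12OO[C@H](C=C1)[C@H](O)[C@@H]2O[Si](CC)(CC)CC)c1ccccc1
F8 | step 2 | [(3aR,7aS)-2,2-dimethyl-3a,7a-dihydro-1,3-benzodioxol-4-yl]lithium | [Li]C1=CC=C[C@@H]2OC(C)(C)O[C@H]12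
F9 | step 2 | (3aR,7aS)-2,2-dimethyl-3a,7a-dihydro-1,3-benzodioxole-4-carbaldehyde | O=CC1=CC=C[C@@H]2OC(C)(C)O[C@H]12
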